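**Retrosynthetic overview**

1. The target comes from the bicyclic diol by angeloylation of the secondary C8 hydroxyl, after fluoride removal of the C8 and C10 silyl ethers.
2. Key disconnection, C5–C6 and O–C12: C6 is both the allylic carbinol next to the Z C4=C5 alkene of the ten-membered carbocycle and the oxygen-bearing carbon of the γ-lactone (O–C6–C7–C11–C12). Vinylation of a C6 aldehyde by the C5 alkenyl iodide therefore creates the alkoxide that closes the lactone on the C12 methyl ester; the ten-membered ring forms first, then the γ-lactone, in one flask.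
3. The seco aldehyde comes from a C7–C8 bond construction: catalyst-controlled 2-(methoxycarbonyl)allylation of a C8 aldehyde with an allyl bromide that carries C6 as a PMB-protected carbinol. The C6 aldehyde is then unveiled by DDQ and Dess–Martin oxidation, so no hydride or palladium–silane reduction ever meets the C1 ketone, the acrylate or the alkenyl iodide.
4. The C8 aldehyde comes from (S)-citramalic acid (C8, C9, C10, C1; C10 stereocentre from the pool) and alkylation of its methyl ketone (C2–C3 bond) with the (Z)-iodoallyl bromide made from propargyl alcohol (C3–C5).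
5. The C10 hydroxyl is held as a triethylsilyl ether until after ring closure, because a free C10 hydroxyl would close a six-membered lactol onto the C6 aldehyde.

Key step: step 18

Locants: germacrane numbering throughout (C1 ketone, C2 and C3 methylenes, C4(CH3)=C5, C6 lactone carbinol, C7, C8 ester carbinol, C9 methylene, C10 tertiary carbinol, C11=C13 methylene, C12 lactone carbonyl).

Assumption: the carbazole bis(oxazoline)–chromium catalyst of step 14 is taken to control the aldehyde face with the substituted allyl bromide as it does with simple allyl bromides; the ligand enantiomer that gives Si-face (8R) addition is used and is written as (S,S).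

**Route**

Step 1
Reactants: 1 propargyl alcohol
Product: 3 (Z)-3-iodo-2-methylprop-2-en-1-ol, via alkenylmagnesium alkoxide 2 (not isolated)
Conditions: MeMgBr (3 equiv), CuI (10 mol %), THF, −10 °C to rt; then I2, −78 to 0 °C
Reagents that add atoms: methylmagnesium bromide (C[Mg]Br); iodine (II)
Why: Copper-catalysed anti carbomagnesiation of the propargylic alkoxide should place the methyl group on the internal carbon and magnesium on the terminus cis to the CH2O group through a five-membered chelate, and iodinolysis with retention then gives the Z iodide.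

Step 2
Reactants: 3 (Z)-3-iodo-2-methylprop-2-en-1-ol
Product: 4 (Z)-3-bromo-1-iodo-2-methylprop-1-ene
Conditions: CBr4, PPh3, CH2Cl2, 0 °C
Reagents that add atoms: tetrabromomethane (BrC(Br)(Br)Br)
Why: Appel bromination displaces the alkoxyphosphonium ion of the primary allylic alcohol by SN2 and leaves the alkenyl iodide and its geometry untouched.

Step 3
Reactants: 5 (S)-citramalic acid
Product: 6 2-[(4S)-2,2,4-trimethyl-5-oxo-1,3-dioxolan-4-yl]acetic acid
Conditions: 2,2-dimethoxypropane, p-TsOH (cat.), rt
Reagents that add atoms: 2,2-dimethoxypropane (COC(C)(C)OC)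
Why: Acid-catalysed acetal exchange ties the tertiary hydroxyl and its neighbouring carboxyl (C1) into a 1,3-dioxolan-4-one, which tells the two carboxyl groups apart without touching the C10 stereocentre.

Step 4
Reactants: 6 2-[(4S)-2,2,4-trimethyl-5-oxo-1,3-dioxolan-4-yl]acetic acid
Product: 7 (5S)-5-(2-hydroxyethyl)-2,2,5-trimethyl-1,3-dioxolan-4-one
Conditions: BH3·SMe2, THF, 0 °C to rt; MeOH quench
Reagents that add atoms: none
Why: Borane reduces the free carboxylic acid (C8) through its acyloxyborane much faster than the dioxolanone carbonyl, so the C8 primary alcohol should form selectively.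

Step 5
Reactants: 7 (5S)-5-(2-hydroxyethyl)-2,2,5-trimethyl-1,3-dioxolan-4-one
Product: 8 (2S)-2,4-dihydroxy-N-methoxy-N,2-dimethylbutanamide
Conditions: MeNHOMe·HCl, iPrMgCl, THF, −20 to 0 °C
Reagents that add atoms: N,O-dimethylhydroxylamine hydrochloride (CNOC.Cl)
Why: The magnesium amide opens the activated dioxolanone by acyl substitution with loss of acetone (Weinreb amide formation), and any hydroxy lactone formed from 7 by acyl transfer is opened to the same amide.

Step 6
Reactants: 8 (2S)-2,4-dihydroxy-N-methoxy-N,2-dimethylbutanamide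
Product: 9 (2S)-N-methoxy-N,2-dimethyl-2,4-bis(triethylsilyloxy)butanamide
Conditions: TESOTf, 2,6-lutidine, CH2Cl2, −78 to 0 °C
Reagents that add atoms: triethylsilyl trifluoromethanesulfonate (CC[Si](CC)(CC)OS(=O)(=O)C(F)(F)F)
Why: A silyl triflate with a hindered pyridine base silylates the primary (C8) and the tertiary (C10) hydroxyl alike.

Step 7
Reactants: 9 (2S)-N-methoxy-N,2-dimethyl-2,4-bis(triethylsilyloxy)butanamide
Product: 10 (3S)-3-methyl-3,5-bis(triethylsilyloxy)pentan-2-one
Conditions: MeMgBr, THF, 0 °C to rt
Reagents that add atoms: methylmagnesium bromide (C[Mg]Br)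
Why: Grignard addition to the Weinreb amide stops at the chelated tetrahedral intermediate, so hydrolysis should give the methyl ketone (C1 carbonyl, C2 methyl) without over-addition.

Step 8
Reactants: 10 (3S)-3-methyl-3,5-bis(triethylsilyloxy)pentan-2-one; 4 (Z)-3-bromo-1-iodo-2-methylprop-1-ene
Product: 12 (3S,7Z)-8-iodo-3,7-dimethyl-1,3-bis(triethylsilyloxy)oct-7-en-4-one, via lithium enolate 11 (not isolated)
Conditions: LiN(iPr)2, THF, −78 °C; then 4, DMPU, −78 to −30 °C
Reagents that add atoms: none
Why: C10 is quaternary, so the ketone can only enolise toward the methyl group, and SN2 alkylation of this single lithium enolate by the reactive allylic bromide forms the C2–C3 bond with the Z alkenyl iodide intact.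

Step 9
Reactants: 12 (3S,7Z)-8-iodo-3,7-dimethyl-1,3-bis(triethylsilyloxy)oct-7-en-4-one
Product: 14 (3S,7Z)-8-iodo-3,7-dimethyl-4-oxo-3-(triethylsilyloxy)oct-7-enal, via alkoxysulfonium chloride 13 (not isolated)
Conditions: (COCl)2, DMSO, CH2Cl2, −78 to −40 °C; then Et3N, −78 to 0 °C
Reagents that add atoms: none
Why: Under Swern conditions the chlorosulfonium reagent cleaves the unhindered primary triethylsilyl ether and the alkoxysulfonium ion is oxidised to the C8 aldehyde in the same operation, while the tertiary silyl ether at C10 is too hindered to react; the keto aldehyde is used directly.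

Step 10
Reactants: 15 (Z)-but-2-ene-1,4-diol
Product: 16 (Z)-1,4-bis[(4-methoxybenzyl)oxy]but-2-ene
Conditions: NaH, PMBCl, Bu4NI (cat.), DMF, 0 °C to rt
Reagents that add atoms: 4-methoxybenzyl chloride (COc1ccc(CCl)cc1)
Why: Williamson etherification of both primary allylic hydroxyls.

Step 11
Reactants: 16 (Z)-1,4-bis[(4-methoxybenzyl)oxy]but-2-ene
Product: 18 2-[(4-methoxybenzyl)oxy]acetaldehyde, via ozonide 17 (not isolated)
Conditions: O3, CH2Cl2, −78 °C; then PPh3, −78 °C to rt
Reagents that add atoms: ozone (O=[O+][O-])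
Why: Ozonolysis of the symmetrical alkene with reductive work-up should give two equivalents of the aldehyde.

Step 12
Reactants: 18 2-[(4-methoxybenzyl)oxy]acetaldehyde; 19 methyl acrylate
Product: 20 methyl 3-hydroxy-4-[(4-methoxybenzyl)oxy]-2-methylidenebutanoate (racemic)
Conditions: DABCO, 1,4-dioxane/H2O, rt
Reagents that add atoms: none
Why: Morita–Baylis–Hillman reaction, in which the amine adds to the acrylate, the zwitterionic enolate attacks the activated α-alkoxy aldehyde and the amine is then eliminated; the carbinol centre is removed in the next step.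

Step 13
Reactants: 20 methyl 3-hydroxy-4-[(4-methoxybenzyl)oxy]-2-methylidenebutanoate
Product: 21 methyl (2Z)-2-(bromomethyl)-4-[(4-methoxybenzyl)oxy]but-2-enoate
Conditions: NBS, Me2S, CH2Cl2, 0 °C to rt
Reagents that add atoms: N-bromosuccinimide (O=C1CCC(=O)N1Br)
Why: The halosulfonium reagent activates the allylic hydroxyl and bromide attacks in SN2' fashion, which should give the thermodynamically preferred Z 2-(bromomethyl)enoate with the CH2OPMB group trans to the ester.

Step 14
Reactants: 14 (3S,7Z)-8-iodo-3,7-dimethyl-4-oxo-3-(triethylsilyloxy)oct-7-enal; 21 methyl (2Z)-2-(bromomethyl)-4-[(4-methoxybenzyl)oxy]but-2-enoate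
Product: 24 methyl (3S,4R,6S,10Z)-4-hydroxy-11-iodo-3-{[(4-methoxybenzyl)oxy]methyl}-6,10-dimethyl-2-methylidene-7-oxo-6-(triethylsilyloxy)undec-10-enoate [germacrane locants 7S,8R,10S], via allylchromium reagent 22 (not isolated), via trimethylsilyl ether 23 (not isolated)
Conditions: CrCl2 (10 mol %), (S,S)-1,8-bis(4-isopropyl-4,5-dihydrooxazol-2-yl)-3,6-diphenyl-9H-carbazole (12 mol %), Mn powder, iPr2NEt, TMSCl, THF, rt; then 10% aq. citric acid, THF, 0 °C
Reagents that add atoms: none
Why: Catalytic asymmetric Nozaki–Hiyama allylation, in which the allylchromium reagent adds through C7 in a chair transition state to the aldehyde alone (ketone and alkenyl iodide are inert without nickel); the Z-type geometry of the 2-(methoxycarbonyl)allyl unit gives the 7,8-syn adduct, the ligand selects the Si face of the C8 aldehyde, and silylation of the chromium alkoxide by TMSCl turns the catalyst over and keeps the C8 oxygen off the C12 ester until mild acid removes the trimethylsilyl group.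

Step 15
Reactants: 24 the C8 alcohol of step 14
Product: 25 methyl (3S,4R,6S,10Z)-4-(tert-butyldimethylsilyloxy)-11-iodo-3-{[(4-methoxybenzyl)oxy]methyl}-6,10-dimethyl-2-methylidene-7-oxo-6-(triethylsilyloxy)undec-10-enoate
Conditions: TBSOTf, 2,6-lutidine, CH2Cl2, −78 °C
Reagents that add atoms: tert-butyldimethylsilyl trifluoromethanesulfonate (CC(C)(C)[Si](C)(C)OS(=O)(=O)C(F)(F)F)
Why: Low-temperature silylation caps the secondary C8 hydroxyl before it can lactonise onto the C12 ester, and it drains any five-membered hemiketal formed with the C1 ketone through the open-chain alcohol.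

Step 16
Reactants: 25 the C8 TBS ether of step 15
Product: 26 methyl (3S,4R,6S,10Z)-4-(tert-butyldimethylsilyloxy)-3-(hydroxymethyl)-11-iodo-6,10-dimethyl-2-methylidene-7-oxo-6-(triethylsilyloxy)undec-10-enoate
Conditions: DDQ, CH2Cl2/pH 7 buffer, 0 °C
Reagents that add atoms: none
Why: DDQ oxidises the electron-rich PMB ether by hydride abstraction and the hemiacetal collapses in the buffered aqueous phase, which frees the C6 primary alcohol under neutral conditions that spare the silyl ethers, the alkenyl iodide, the ketone and the acrylate; the alcohol is oxidised at once.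

Step 17
Reactants: 26 the C6 primary alcohol of step 16
Product: 27 methyl (3R,4R,6S,10Z)-4-(tert-butyldimethylsilyloxy)-3-formyl-11-iodo-6,10-dimethyl-2-methylidene-7-oxo-6-(triethylsilyloxy)undec-10-enoate [open-chain C6 aldehyde; germacrane locants 7R,8R,10S]
Conditions: Dess–Martin periodinane, NaHCO3, CH2Cl2, 0 °C
Reagents that add atoms: none
Why: Buffered Dess–Martin oxidation gives the aldehyde without strong base or acid, so the doubly activated C7 hydrogen and the β-silyloxy group should survive; the aldehyde is filtered through a short pad and used at once.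

Step 18
Reactants: 27 the open-chain C6 aldehyde of step 17
Product: 30 (4Z,6R,7S,8R,10S)-8-(tert-butyldimethylsilyloxy)-1-oxo-10-(triethylsilyloxy)germacra-4,11(13)-dien-12,6-olide, via alkenylchromium 28 (not isolated), via macrocyclic chromium alkoxide 29 (not isolated)
Conditions: CrCl2 (10 equiv), NiCl2 (2 mol % of CrCl2), degassed DMSO/THF, rt, 27 added by syringe pump to 2 mM; aq. NH4Cl work-up
Reagents that add atoms: none
Why: Zerovalent nickel, formed from NiCl2 and CrCl2, inserts into the C5–I bond with retention, passes the alkenyl group to trivalent chromium, and alkenylchromium 28 adds to the C6 aldehyde; the closest known reaction type is the Nozaki–Hiyama–Kishi macrocyclisation of iodoalkenyl aldehydes with lactonisation of the new alkoxide on a neighbouring ester. The ten-membered carbocycle closes by this intramolecular carbonyl addition (C5–C6 bond) under high dilution, and the γ-lactone then closes by 5-exo-trig acyl substitution of the C6 chromium alkoxide 29 on the C12 methyl ester (O–C12 bond) with loss of methoxide. The new C6 stereocentre should follow Felkin–Anh addition: the tether holds the C8 branch anti to the forming C5–C6 bond, so C5 approaches past the C7 hydrogen and not past the acrylate, which gives 6R and the trans-fused lactone. The Z geometry of C4=C5 is carried over from the iodide because both metal transfers go with retention. The step needs aldehyde-over-ketone selectivity, which organochromium reagents provide, and it needs a C10 oxygen that cannot form a lactol with the C6 aldehyde and a C8 oxygen that cannot compete for the ester, which the triethylsilyl and TBS ethers secure.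

Step 19
Reactants: 30 the bis-silylated lactone of step 18
Product: 31 (4Z,6R,7R,8R,10S)-8,10-dihydroxy-1-oxogermacra-4,11(13)-dien-12,6-olide
Conditions: HF·pyridine, pyridine, THF, 0 °C to rt
Reagents that add atoms: none
Why: Buffered fluoride cleaves the secondary TBS ether and the tertiary triethylsilyl ether under conditions too weakly basic to add to the α-methylene lactone or to shift the α-ketol.

Step 20
Reactants: 31 the diol lactone of step 19; 32 angelic acid
Product: 34 (4Z,6R,7R,8R,10S)-8-angeloyloxy-10-hydroxy-1-oxogermacra-4,11(13)-dien-12,6-olide (CNP0345906.2), via mixed anhydride 33 (not isolated)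
Conditions: 2,4,6-trichlorobenzoyl chloride, Et3N, toluene, rt; then 31, toluene, 70 °C, no DMAP
Reagents that add atoms: none
Why: Yamaguchi-type mixed-anhydride acylation, in which the secondary C8 hydroxyl attacks the angeloyl carbonyl because the trichlorobenzoyl carbonyl is shielded by its two ortho chlorines; the tertiary C10 hydroxyl is too hindered to react, and leaving out a nucleophilic catalyst should keep the Z geometry of the angelate.

**Compound list**

1 | propargyl alcohol | C#CCO | starting material
2 | (Z)-alkenylmagnesium alkoxide from carbomagnesiation (not isolated) | Br[Mg]OC/C(C)=C\[Mg]Br | intermediate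
3 | (Z)-3-iodo-2-methylprop-2-en-1-ol | OC/C(C)=C\I | intermediate
4 | (Z)-3-bromo-1-iodo-2-methylprop-1-ene | BrC/C(C)=C\I | intermediate
5 | (S)-citramalic acid | OC(=O)[C@@](C)(O)CC(=O)O | starting material
6 | 2-[(4S)-2,2,4-trimethyl-5-oxo-1,3-dioxolan-4-yl]acetic acid | O=C1OC(C)(C)O[C@@]1(C)CC(=O)O | intermediate
7 | (5S)-5-(2-hydroxyethyl)-2,2,5-trimethyl-1,3-dioxolan-4-one | O=C1OC(C)(C)O[C@@]1(C)CCO | intermediate
8 | (2S)-2,4-dihydroxy-N-methoxy-N,2-dimethylbutanamide | CON(C)C(=O)[C@@](C)(O)CCO | intermediate
9 | (2S)-N-methoxy-N,2-dimethyl-2,4-bis(triethylsilyloxy)butanamide | CON(C)C(=O)[C@@](C)(O[Si](CC)(CC)CC)CCO[Si](CC)(CC)CC | intermediate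
10 | (3S)-3-methyl-3,5-bis(triethylsilyloxy)pentan-2-one | CC(=O)[C@@](C)(O[Si](CC)(CC)CC)CCO[Si](CC)(CC)CC | intermediate
11 | lithium enolate of 10 (not isolated) | [Li]OC(=C)[C@@](C)(O[Si](CC)(CC)CC)CCO[Si](CC)(CC)CC | intermediate
12 | (3S,7Z)-8-iodo-3,7-dimethyl-1,3-bis(triethylsilyloxy)oct-7-en-4-one | I/C=C(/C)CCC(=O)[C@@](C)(O[Si](CC)(CC)CC)CCO[Si](CC)(CC)CC | intermediate
13 | C8 alkoxydimethylsulfonium chloride from 12 (not isolated) | C[S+](C)OCC[C@](C)(O[Si](CC)(CC)CC)C(=O)CC/C(C)=C\I.[Cl-] | intermediate
14 | (3S,7Z)-8-iodo-3,7-dimethyl-4-oxo-3-(triethylsilyloxy)oct-7-enal (C8 aldehyde, C10 OTES, C1 ketone, Z C5 iodide) | O=CC[C@](C)(O[Si](CC)(CC)CC)C(=O)CC/C(C)=C\I | intermediate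
15 | (Z)-but-2-ene-1,4-diol | OC/C=C\CO | starting material
16 | (Z)-1,4-bis[(4-methoxybenzyl)oxy]but-2-ene | COc1ccc(COC/C=C\COCc2ccc(OC)cc2)cc1 | intermediate
17 | 3,5-bis{[(4-methoxybenzyl)oxy]methyl}-1,2,4-trioxolane (ozonide, not isolated) | COc1ccc(COCC2OOC(COCc3ccc(OC)cc3)O2)cc1 | intermediate
18 | 2-[(4-methoxybenzyl)oxy]acetaldehyde | COc1ccc(COCC=O)cc1 | intermediate
19 | methyl acrylate | C=CC(=O)OC | starting material
20 | methyl 3-hydroxy-4-[(4-methoxybenzyl)oxy]-2-methylidenebutanoate (racemic) | COC(=O)C(=C)C(O)COCc1ccc(OC)cc1 | intermediate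
21 | methyl (2Z)-2-(bromomethyl)-4-[(4-methoxybenzyl)oxy]but-2-enoate | COC(=O)/C(CBr)=C/COCc1ccc(OC)cc1 | intermediate
22 | allylchromium reagent from 21 (not isolated; chiral ligand omitted) | COC(=O)/C(C[Cr](Cl)Cl)=C/COCc1ccc(OC)cc1 | intermediate
23 | C8 trimethylsilyl ether of 24 (not isolated; 7S,8R,10S) | COc1ccc(COC[C@H](C(=C)C(=O)OC)[C@H](O[Si](C)(C)C)C[C@](C)(O[Si](CC)(CC)CC)C(=O)CC/C(C)=C\I)cc1 | intermediate
24 | methyl (3S,4R,6S,10Z)-4-hydroxy-11-iodo-3-{[(4-methoxybenzyl)oxy]methyl}-6,10-dimethyl-2-methylidene-7-oxo-6-(triethylsilyloxy)undec-10-enoate (C6 OPMB, C7 acrylate, C8 OH, C10 OTES; 7S,8R,10S) | COc1ccc(COC[C@H](C(=C)C(=O)OC)[C@H](O)C[C@](C)(O[Si](CC)(CC)CC)C(=O)CC/C(C)=C\I)cc1 | intermediate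
25 | C8 TBS ether of 24 (7S,8R,10S) | COc1ccc(COC[C@H](C(=C)C(=O)OC)[C@H](O[Si](C)(C)C(C)(C)C)C[C@](C)(O[Si](CC)(CC)CC)C(=O)CC/C(C)=C\I)cc1 | intermediate
26 | C6 primary alcohol: methyl (3S,4R,6S,10Z)-4-(tert-butyldimethylsilyloxy)-3-(hydroxymethyl)-11-iodo-6,10-dimethyl-2-methylidene-7-oxo-6-(triethylsilyloxy)undec-10-enoate | OC[C@H](C(=C)C(=O)OC)[C@H](O[Si](C)(C)C(C)(C)C)C[C@](C)(O[Si](CC)(CC)CC)C(=O)CC/C(C)=C\I | intermediate
27 | open-chain C6 aldehyde with C7 acrylate ester, C8 OTBS, C10 OTES, C1 ketone and Z C5 iodide (7R,8R,10S; same spatial arrangement at C7 as 26, the descriptor changes with the CHO priority) | O=C[C@H](C(=C)C(=O)OC)[C@H](O[Si](C)(C)C(C)(C)C)C[C@](C)(O[Si](CC)(CC)CC)C(=O)CC/C(C)=C\I | intermediate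
28 | C5 alkenylchromium dichloride from 27 (not isolated) | O=C[C@H](C(=C)C(=O)OC)[C@H](O[Si](C)(C)C(C)(C)C)C[C@](C)(O[Si](CC)(CC)CC)C(=O)CC/C(C)=C\[Cr](Cl)Cl | intermediate
29 | ten-membered C6 chromium alkoxide with the C12 methyl ester intact (not isolated) | COC(=O)C(=C)[C@H]1[C@H](O[Cr](Cl)Cl)/C=C(/C)CCC(=O)[C@@](C)(O[Si](CC)(CC)CC)C[C@H]1O[Si](C)(C)C(C)(C)C | intermediate
30 | (4Z,6R,7S,8R,10S)-8-(tert-butyldimethylsilyloxy)-1-oxo-10-(triethylsilyloxy)germacra-4,11(13)-dien-12,6-olide (7S only through the CIP rank of the silyl ether; same spatial arrangement as in 31) | C=C1C(=O)O[C@@H]2/C=C(/C)CCC(=O)[C@@](C)(O[Si](CC)(CC)CC)C[C@@H](O[Si](C)(C)C(C)(C)C)[C@@H]12 | intermediate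
31 | (4Z,6R,7R,8R,10S)-8,10-dihydroxy-1-oxogermacra-4,11(13)-dien-12,6-olide | C=C1C(=O)O[C@@H]2/C=C(/C)CCC(=O)[C@@](C)(O)C[C@@H](O)[C@@H]12 | intermediate
32 | angelic acid | C/C=C(/C)C(=O)O | starting material
33 | angelic 2,4,6-trichlorobenzoic anhydride (not isolated) | C/C=C(/C)C(=O)OC(=O)c1c(Cl)cc(Cl)cc1Cl | intermediate
34 | (4Z,6R,7R,8R,10S)-8-angeloyloxy-10-hydroxy-1-oxogermacra-4,11(13)-dien-12,6-olide (CNP0345906.2) | C=C1C(=O)O[C@@H]2/C=C(/C)CCC(=O)[C@@](C)(O)C[C@@H](OC(=O)/C(C)=C\C)[C@@H]12 | target

**Step count**

Total: 20 steps. Longest linear sequence: 14 steps (steps 3–9 and 14–20, from (S)-citramalic acid).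

**Steps most likely to fail**

1. Step 18 (ring closure). The alkenylchromium may add to the other face of the C6 aldehyde, or chains may couple with each other before they cyclise. A 6S alkoxide cannot reach C12 in a trans-fused ring and would be isolated as the hydroxy ester. Fallback: setting out from 27, the macrocyclic 6-epi hydroxy ester F1 obtained under the same chromium conditions would be hydrolysed at the methyl ester with Me3SnOH (1,2-dichloroethane, 70 °C) to the 6-epi hydroxy acid F2. F2 would then be closed by Mitsunobu lactonisation (PPh3, DIAD, toluene, 0 °C), which forms the O–C6 bond by SN2 displacement with inversion instead of by acyl substitution. The route is rejoined at 30.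

2. Step 14 (C7–C8 bond). The catalyst may give poor facial control at the C8 aldehyde, or the C8 chromium alkoxide may attack the C12 ester before it is silylated. Fallback: setting out from 14 and 21, a Barbier allylation with indium powder in THF/H2O at rt should give the free 7,8-syn alcohols directly through a chair transition state, with protonation in place of a chromium alkoxide. Facial selectivity is then left to the substrate, and 24 would be separated by chromatography from its 7R,8S diastereomer F3. The route is rejoined at 24.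

3. Step 8 (C2–C3 bond). Proton transfer between the enolate and the product may lead to double alkylation, and the silyl group may migrate from the C10 oxygen to the enolate oxygen on warming. Fallback: setting out from 10, condensation with 1,1-dimethylhydrazine (4 Å molecular sieves, toluene, 80 °C) would give the N,N-dimethylhydrazone F4. Its aza-enolate (LiN(iPr)2, THF, 0 °C) would be alkylated once with 4 at −78 °C to give the alkylated hydrazone F5, and buffered CuCl2 in THF/H2O (pH 7) would hydrolyse F5 to the ketone. The route is rejoined at 12.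

**Further compounds**

F1 | step 18 | ten-membered 6-epi hydroxy ester (6S,7S,8R,10S) with C12 methyl ester, C8 OTBS and C10 OTES | COC(=O)C(=C)[C@H]1[C@@H](O)/C=C(/C)CCC(=O)[C@@](C)(O[Si](CC)(CC)CC)C[C@H]1O[Si](C)(C)C(C)(C)C
F2 | step 18 | ten-membered 6-epi hydroxy acid (6S,7S,8R,10S) with C8 OTBS and C10 OTES | OC(=O)C(=C)[C@H]1[C@@H](O)/C=C(/C)CCC(=O)[C@@](C)(O[Si](CC)(CC)CC)C[C@H]1O[Si](C)(C)C(C)(C)C
F3 | step 14 | methyl (3R,4S,6S,10Z)-4-hydroxy-11-iodo-3-{[(4-methoxybenzyl)oxy]methyl}-6,10-dimethyl-2-methylidene-7-oxo-6-(triethylsilyloxy)undec-10-enoate (7R,8S diastereomer of 24) | COc1ccc(COC[C@@H](C(=C)C(=O)OC)[C@@H](O)C[C@](C)(O[Si](CC)(CC)CC)C(=O)CC/C(C)=C\I)cc1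
F4 | step 8 | (E)-N,N-dimethylhydrazone of (3S)-3-methyl-3,5-bis(triethylsilyloxy)pentan-2-one | CN(C)/N=C(\C)[C@@](C)(O[Si](CC)(CC)CC)CCO[Si](CC)(CC)CC
F5 | step 8 | (E)-N,N-dimethylhydrazone of (3S,7Z)-8-iodo-3,7-dimethyl-1,3-bis(triethylsilyloxy)oct-7-en-4-one | CN(C)/N=C(\CC/C(C)=C\I)[C@@](C)(O[Si](CC)(CC)CC)CCO[Si](CC)(CC)CC
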